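**Assumptions**
- Germacrane numbering is used throughout: C8 carries the methacrylate, C2 is the ketal carbon, C6/C7 are the lactone fusion carbons. Read from the SMILES, the target is (2S,5S,6S,7R,8S) with a 1(10)Z olefin.
- 4-Methyl-5,6-dihydro-2H-pyran-2-one (CAS 2381-87-5) is taken as a catalogue compound.
- In step 5 the (R)-BINOL catalyst is assumed to give the (S,S) adduct; if the first run gives the antipode, (S)-BINOL is used.

## Retrosynthetic overview
1. The bridging dihydrofuran ketal is formed last: the C5–OH adds across the ring to a C2 dienone and the hemiketal is methanolysed; the bridge fixes C2.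
2. The 10-membered carbocycle and the α-methylene lactone come from one C7–C8 bond: a samarium ketyl radical at C8 adds to a butenolide and expels thiolate (sets C7 and C8).
3. The open chain comes from a C2–C3 Ni/Cr coupling of a (Z)-vinyl iodide with a lactol whose ring supplies the Z C1=C10 olefin.
4. C5–C6 and both of their stereocentres come from a catalytic asymmetric vinylogous Mukaiyama aldol of a silyloxyfuran with a (Z)-iodoenal.
5. Ring order: butenolide (present from the start) → 10-membered carbocycle with γ-lactone → bridged dihydrofuran ketal.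

## Route

**Step 1**
Reactants: 1, prop-2-yn-1-ol
Product: 2, (Z)-3-iodo-2-methylprop-2-en-1-ol
Conditions: MeMgBr (2.5 equiv), CuI (10 mol %), THF, −10 °C → rt; then I2, −78 → 0 °C
Reagents that add atoms: methylmagnesium bromide, C[Mg]Br; iodine, II
Why: Cu-catalysed anti-carbomagnesiation of the propargylic alkoxide (Duboudin–Jousseaume) gives a chelated (Z)-alkenylmagnesium that is iodinated with retention, fixing the Z C3=C4 geometry (iodine cis to the carbinol carbon).

**Step 2**
Reactants: 2, (Z)-3-iodo-2-methylprop-2-en-1-ol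
Product: 3, (Z)-3-iodo-2-methylprop-2-enal
Conditions: MnO2, CH2Cl2, rt, dark
Reagents that add atoms: none
Why: Neutral MnO2 oxidation of an allylic alcohol leaves the vinyl iodide and the Z geometry untouched.

**Step 3**
Reactants: 4, furan-2(5H)-one
Product: 5, 3-[(phenylsulfanyl)methyl]furan-2(5H)-one
Conditions: PhSH, 37 % aq. CH2O, Et3N, EtOH, 70 °C
Reagents that add atoms: formaldehyde, C=O; thiophenol, Sc1ccccc1
Why: Kirby α-(phenylthiomethyl)ation (thiolate conjugate addition, enolate hydroxymethylation, elimination and SN2′ thiol return, a thiolate-mediated Morita–Baylis–Hillman-type sequence) installs the future exocyclic methylene carbon together with its leaving group.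

**Step 4**
Reactants: 5, 3-[(phenylsulfanyl)methyl]furan-2(5H)-one
Product: 6, trimethyl({3-[(phenylsulfanyl)methyl]furan-2-yl}oxy)silane
Conditions: TMSOTf, Et3N, CH2Cl2, 0 °C; used crude after filtration and concentration
Reagents that add atoms: trimethylsilyl triflate, C[Si](C)(C)OS(=O)(=O)C(F)(F)F
Why: Soft enolisation and O-silylation give the aromatic 2-silyloxyfuran, the vinylogous silyl ketene acetal needed for γ-selective aldol chemistry.

**Step 5**
Reactants: 3, (Z)-3-iodo-2-methylprop-2-enal; 6, the silyloxyfuran
Product: 7, (5S)-5-[(1S,2Z)-1-hydroxy-3-iodo-2-methylprop-2-en-1-yl]-3-[(phenylsulfanyl)methyl]furan-2(5H)-one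
Conditions: Ti(OiPr)4/(R)-BINOL (20 mol %), Et2O, −20 °C; then TFA, THF/H2O
Reagents that add atoms: none
Why: Catalytic asymmetric vinylogous Mukaiyama aldol: γ-attack through the Lewis-acid synclinal open transition state gives the syn (threo) adduct, and the Ti–BINOL complex selects the aldehyde face, setting C5 and C6 both as S.

**Step 6**
Reactants: 8, 4-methyl-5,6-dihydro-2H-pyran-2-one
Product: 9, 4-methyl-5,6-dihydro-2H-pyran-2-ol (racemic lactol)
Conditions: DIBAL-H (1.05 equiv), CH2Cl2, −78 °C; Rochelle salt
Reagents that add atoms: none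
Why: 1,2-Reduction of the unsaturated δ-lactone stops at the lactol, a masked (Z)-5-hydroxy-3-methylpent-2-enal whose Z geometry is inherited from the ring.

**Step 7**
Reactants: 7, the vinyl iodide; 9, the lactol
Product: 10, (5S)-5-[(1S,2Z,5Z)-1,4,8-trihydroxy-2,6-dimethylocta-2,5-dien-1-yl]-3-[(phenylsulfanyl)methyl]furan-2(5H)-one (mixture of epimers at side-chain C4 = germacrane C2)
Conditions: CrCl2 (6 equiv), NiCl2 (2 mol %), DMSO/THF, rt
Reagents that add atoms: none
Why: Nozaki–Hiyama–Kishi coupling: the alkenylchromium (Z retained) adds chemoselectively to the aldehyde tautomer of the lactol in the presence of free hydroxyls, the butenolide and the sulfide; the new C2 carbinol centre is unselective and is erased in step 12.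

**Step 8**
Reactants: 10, the triol
Product: 11, (5S)-5-[(1S,2Z,5Z)-2,6-dimethyl-1,4,8-tris(triethylsilyloxy)octa-2,5-dien-1-yl]-3-[(phenylsulfanyl)methyl]furan-2(5H)-one
Conditions: TESOTf, 2,6-lutidine, CH2Cl2, −78 → 0 °C
Reagents that add atoms: triethylsilyl triflate, CC[Si](CC)(CC)OS(=O)(=O)C(F)(F)F
Why: Exhaustive silylation protects all three hydroxyls so that the primary one can be singled out in the next step.

**Step 9**
Reactants: 11, the tris-TES ether
Product: 12, (3Z,6Z,8S)-3,7-dimethyl-8-{(2S)-5-oxo-4-[(phenylsulfanyl)methyl]-2,5-dihydrofuran-2-yl}-5,8-bis(triethylsilyloxy)octa-3,6-dienal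
Conditions: (COCl)2, DMSO, CH2Cl2, −78 → −30 °C; then iPr2NEt, −78 °C, cold buffered work-up
Reagents that add atoms: none
Why: Under Swern conditions a primary TES ether is cleaved and oxidised directly to the aldehyde while secondary TES ethers survive.

**Step 10 (key step)**
Reactants: 12, the aldehyde
Product: 13, (3aR,4S,6Z,9Z,11S,11aS)-4-hydroxy-6,10-dimethyl-3-methylidene-8,11-bis(triethylsilyloxy)-3a,4,5,8,11,11a-hexahydrocyclodeca[b]furan-2(3H)-one (C8 of this name = germacrane C2, epimer mixture)
Conditions: SmI2 (2.5 equiv, 0.1 M in THF) added over 4 h to 12 (2 mM in THF), −78 → −30 °C, no HMPA; AcOH/pH 7 buffer quench at −78 °C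
Reagents that add atoms: none
Why: Proposed new method: SmI2 reduces the aldehyde to a samarium ketyl radical that adds 10-exo-trig to the butenolide β-carbon anti to the C6 side chain (sets 7R, trans lactone), the resulting α-lactone radical/Sm enolate expels phenylthiolate to unveil the exocyclic methylene, and a Sm(III)-bridged ketyl–lactone-carbonyl transition state (O8 gauche to C11, C9 anti to C6) is expected to give 8S; the closest known chemistry is SmI2 ketyl–acrylate/butenolide coupling, 8-membered ketyl–olefin cyclisation and radical allyl transfer from allyl sulfides.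

**Step 11**
Reactants: 13, the macrocyclic alcohol
Product: 14, the C8 methacrylate of 13
Conditions: methacryloyl chloride, Et3N, DMAP (cat.), CH2Cl2, 0 °C
Reagents that add atoms: methacryloyl chloride, C=C(C)C(=O)Cl
Why: DMAP-catalysed acylation of the only free hydroxyl proceeds with retention at C8.

**Step 12**
Reactants: 14, the methacrylate
Product: 15, (3aR,4S,6Z,9Z,11S,11aS)-6,10-dimethyl-3-methylidene-2,8-dioxo-11-(triethylsilyloxy)-2,3,3a,4,5,8,11,11a-octahydrocyclodeca[b]furan-4-yl 2-methylprop-2-enoate
Conditions: DDQ (1.5 equiv), CH2Cl2/pH 7 buffer (10:1), 0 °C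
Reagents that add atoms: none
Why: DDQ abstracts hydride from the doubly allylic C2–H of the silyl ether (DDQ oxidation of allylic silyl ethers) to give the cross-conjugated dienone directly, converging both C2 epimers; the mono-allylic, lactone-deactivated C5 silyl ether is left alone and the ring holds both Z olefins.

**Step 13**
Reactants: 15, the dienone
Product: 16, 2-deethoxy-2β-methoxyphantomolin (target)
Conditions: PPTS (0.2 equiv), MeOH/HC(OMe)3, 0 °C → rt
Reagents that add atoms: methanol, CO
Why: Acidic desilylation frees the C5 hydroxyl, which adds transannularly to the C2 ketone, and methanolysis of the bridged hemiketal gives the methyl ketal; the 2,5-oxygen bridge can only span the ring cis, so C2 is set as S (methoxy exo) under thermodynamic control, and dehydration to a furan is blocked by the strain of the bridge.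

## Compound list
1 | prop-2-yn-1-ol | C#CCO | starting material
2 | (Z)-3-iodo-2-methylprop-2-en-1-ol | OC/C(C)=C\I | intermediate
3 | (Z)-3-iodo-2-methylprop-2-enal | O=C/C(C)=C\I | intermediate
4 | furan-2(5H)-one | O=C1OCC=C1 | starting material
5 | 3-[(phenylsulfanyl)methyl]furan-2(5H)-one | O=C1OCC=C1CSc1ccccc1 | intermediate
6 | trimethyl({3-[(phenylsulfanyl)methyl]furan-2-yl}oxy)silane | C[Si](C)(C)Oc1occc1CSc1ccccc1 | intermediate
7 | (5S)-5-[(1S,2Z)-1-hydroxy-3-iodo-2-methylprop-2-en-1-yl]-3-[(phenylsulfanyl)methyl]furan-2(5H)-one | I/C=C(C)\[C@H](O)[C@H]1OC(=O)C(CSc2ccccc2)=C1 | intermediate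
8 | 4-methyl-5,6-dihydro-2H-pyran-2-one | CC1=CC(=O)OCC1 | starting material
9 | 4-methyl-5,6-dihydro-2H-pyran-2-ol | CC1=CC(O)OCC1 | intermediate
10 | (5S)-5-[(1S,2Z,5Z)-1,4,8-trihydroxy-2,6-dimethylocta-2,5-dien-1-yl]-3-[(phenylsulfanyl)methyl]furan-2(5H)-one (C2 epimers) | OCC/C(C)=C\C(O)/C=C(C)\[C@H](O)[C@H]1OC(=O)C(CSc2ccccc2)=C1 | intermediate
11 | tris-TES ether of 10 | CC[Si](CC)(CC)OCC/C(C)=C\C(O[Si](CC)(CC)CC)/C=C(C)\[C@H](O[Si](CC)(CC)CC)[C@H]1OC(=O)C(CSc2ccccc2)=C1 | intermediate
12 | (3Z,6Z,8S)-3,7-dimethyl-8-{(2S)-5-oxo-4-[(phenylsulfanyl)methyl]-2,5-dihydrofuran-2-yl}-5,8-bis(triethylsilyloxy)octa-3,6-dienal | O=CC/C(C)=C\C(O[Si](CC)(CC)CC)/C=C(C)\[C@H](O[Si](CC)(CC)CC)[C@H]1OC(=O)C(CSc2ccccc2)=C1 | intermediate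
13 | (3aR,4S,6Z,9Z,11S,11aS)-4-hydroxy-6,10-dimethyl-3-methylidene-8,11-bis(triethylsilyloxy)-3a,4,5,8,11,11a-hexahydrocyclodeca[b]furan-2(3H)-one | O[C@H]1C/C(C)=C\C(O[Si](CC)(CC)CC)/C=C(C)\[C@H](O[Si](CC)(CC)CC)[C@H]2OC(=O)C(=C)[C@@H]21 | intermediate
14 | C8 methacrylate of 13 | C=C(C)C(=O)O[C@H]1C/C(C)=C\C(O[Si](CC)(CC)CC)/C=C(C)\[C@H](O[Si](CC)(CC)CC)[C@H]2OC(=O)C(=C)[C@@H]21 | intermediate
15 | macrocyclic C2 dienone, 5-O-TES, 8-O-methacrylate | C=C(C)C(=O)O[C@H]1C/C(C)=C\C(=O)/C=C(C)\[C@H](O[Si](CC)(CC)CC)[C@H]2OC(=O)C(=C)[C@@H]21 | intermediate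
16 | 2-deethoxy-2β-methoxyphantomolin | C=C(C)C(=O)O[C@H]1C/C(C)=C\[C@@]2(OC)C=C(C)[C@H](O2)[C@H]2OC(=O)C(=C)[C@@H]21 | target

## Summary
Total steps: 13.
Longest linear sequence: 10 (steps 1, 2, 5, 7–13; the branch 3, 4, 5, 7–13 is equally long).

Three steps most likely to fail, each with a fallback that changes the approach:
- **Step 10 (SmI2 ketyl macrocyclisation).** Risks are pinacol dimerisation, simple aldehyde reduction, over-reduction of the product, or the wrong C8 epimer. Fallback: make the C7–C8 bond intermolecularly with SmI2 (TES-protected 7 plus (Z)-3-methyl-5-silyloxypent-3-enal), then oxidise the allylic C2 alcohol with MnO2 and close the ring at C2–C3 by intramolecular Ni/Cr coupling of the vinyl iodide. If only the C8 configuration is wrong, step 11 becomes a Mitsunobu esterification with methacrylic acid (inversion).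
- **Step 5 (asymmetric vinylogous aldol).** Risks are modest syn/anti ratio or ee with the α-branched iodoenal and the thioether-bearing furan. Fallback: Brown (Z)-γ-(methoxymethoxy)allyl-diisopinocampheylborane addition to 3 to set the syn C5/C6 diol, then build the butenolide by acylating the C6 oxygen with 2-[(phenylsulfanyl)methyl]acryloyl chloride and ring-closing metathesis.
- **Step 7 (Ni/Cr coupling with a lactol).** Risks are low reactivity of the lactol or Z→E drift of the enal. Fallback: reverse the order of fragment union. Add the vinyllithium from the dimethyl acetal of 3 to lactol 9 before any butenolide is present, silylate, unmask the C5 aldehyde, and use the vinylogous aldol with 6 as the final fragment coupling.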